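## Retrosynthetic overview

1. Schizotenuin A is (R)-rosmarinic acid × 2 minus 4 H. I do not cut the two ester C–O bonds, which is the usual plan (benzofuran diacid plus two danshensu units). I cut the furan ring instead, at C3–C3a (8–5′) and O1–C2, which gives two identical, fully esterified rosmarinate monomers.
2. Only one ring is formed. The furan ring is made first as a trans-2,3-dihydrobenzofuran by Ag2O oxidative homocoupling (key step). DDQ then aromatises it, so the uncontrolled C2/C3 centres vanish and both epimers converge.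
3. Monomer 6 comes from three parts joined in one pot with retention at the carbinol carbon: (R)-danshensu (chiral pool, source of both stereocentres), Meldrum's acid (C8/C9) and 3-BnO-4-HO-benzaldehyde.
4. The 3-O-benzyl group makes the caffeoyl unit behave like a ferulate, with no o-quinone or benzodioxane pathways. All eight benzyl groups leave in one non-reductive last step.

Assumption: commercial sodium danshensu is the natural (R)-enantiomer, and 3-(benzyloxy)-4-hydroxybenzaldehyde is bought as such.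

Abbreviation: DanBn = (1R)-1-(benzyloxycarbonyl)-2-[3,4-bis(benzyloxy)phenyl]ethyl, the O-bound residue of alcohol 2.

## Route

Step 1
Reactants: 1 sodium (2R)-3-(3,4-dihydroxyphenyl)-2-hydroxypropanoate (sodium danshensu)
Product: 2 benzyl (2R)-3-[3,4-bis(benzyloxy)phenyl]-2-hydroxypropanoate (DanBn–OH)
Conditions: BnBr (3.3 equiv), K2CO3 (3 equiv), DMF, Ar, rt, 16 h
Reagents that add atoms: benzyl bromide, BrCc1ccccc1
Why: Williamson ether synthesis and carboxylate SN2 alkylation in one operation, in which K2CO3 ionises only the two phenols (the carboxylate is already ionic), so the much less acidic secondary OH stays free and the purchased (R)-centre is not touched.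

Step 2
Reactants: 2 DanBn–OH; 3 Meldrum's acid; 4 3-(benzyloxy)-4-hydroxybenzaldehyde
Product: 6 benzyl (2R)-2-{[(2E)-3-[3-(benzyloxy)-4-hydroxyphenyl]prop-2-enoyl]oxy}-3-[3,4-bis(benzyloxy)phenyl]propanoate, via malonic half-ester 5 (not isolated)
Conditions: 3 (1.1 equiv), PhMe, 110 °C, 4 h, evaporate; then 4 (1.0 equiv), pyridine, piperidine (0.2 equiv), 55 °C, 24 h
Reagents that add atoms: none
Why: Alcoholysis of Meldrum's acid acylates the carbinol oxygen without breaking its C–O bond (retention), and the Knoevenagel–Doebner condensation of the half-ester with the unprotected p-hydroxybenzaldehyde loses CO2 to give only the (E)-cinnamate, so no phenol protection and no coupling reagent are needed.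

Step 3
Reactants: 6 monomer (two molecules)
Product: 8 trans-octabenzyl-2,3-dihydroschizotenuin A (4′-OH free; both trans ring epimers), via open-chain quinone methide 7 (not isolated)
Conditions: Ag2O (0.55 equiv), dry PhH–acetone 2:1, N2, dark, rt, 20 h; filter through Celite; recover unreacted 6
Reagents that add atoms: none
Why: This is the biomimetic Ag2O phenol oxidative coupling (8–5′ radical dimerisation) standard for 4-hydroxy-3-alkoxycinnamates, in which only the conjugated 4-OH is oxidisable, C8 of one unit bonds to C5′ of the other, and the re-aromatised phenol adds to quinone methide 7 anti to the ester to close the ring trans, while the remote (R)-centres give no facial bias so both trans epimers form, which is harmless because step 4 flattens C2 and C3.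

Step 4
Reactants: 8 trans-dihydrobenzofuran dimer (epimer mixture)
Product: 10 octabenzyl schizotenuin A (4′-OH free), via ring quinone methide 9 (not isolated)
Conditions: DDQ (1.3 equiv), dry 1,4-dioxane, Ar, 80 °C, 8 h
Reagents that add atoms: none
Why: In this DDQ dehydrogenation the free para-OH lets DDQ abstract hydride from the doubly activated C2–H (benzylic and α to oxygen) to give quinone methide 9, whose acidic C3–H (α to the ester) tautomerises to the aromatic benzofuran, so both ring epimers converge to one compound while the side-chain (R)-centres, the (E)-alkene and the benzyl groups are untouched.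

Step 5
Reactants: 10 octabenzyl schizotenuin A
Product: 11 schizotenuin A
Conditions: BCl3 (1 M in CH2Cl2, 20 equiv), C6HMe5 (30 equiv), CH2Cl2, Ar, −78 → 0 °C, 2 h; aq. THF quench; C18 HPLC (H2O–MeCN, 0.1% HCO2H)
Reagents that add atoms: none
Why: Lewis-acid O-alkyl debenzylation with a non-basic cation scavenger (Friedel–Crafts capture of benzyl cation by pentamethylbenzene) removes the six aryl benzyl ethers at −78 °C and the two benzyl esters on warming without reductant or base, so the cinnamate C=C, the two secondary esters (whose α-carbonyl carbinol carbons cannot ionise) and both (R)-centres survive.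

## Compound list

1 | sodium (2R)-3-(3,4-dihydroxyphenyl)-2-hydroxypropanoate (sodium danshensu) | O[C@H](Cc1ccc(O)c(O)c1)C(=O)[O-].[Na+] | starting material
2 | benzyl (2R)-3-[3,4-bis(benzyloxy)phenyl]-2-hydroxypropanoate (DanBn–OH) | O[C@H](Cc1ccc(OCc2ccccc2)c(OCc2ccccc2)c1)C(=O)OCc1ccccc1 | intermediate
3 | Meldrum's acid (2,2-dimethyl-1,3-dioxane-4,6-dione) | CC1(C)OC(=O)CC(=O)O1 | starting material
4 | 3-(benzyloxy)-4-hydroxybenzaldehyde | O=Cc1ccc(O)c(OCc2ccccc2)c1 | starting material
5 | malonic acid mono-DanBn ester (3-(DanBn-oxy)-3-oxopropanoic acid), not isolated | OC(=O)CC(=O)O[C@H](Cc1ccc(OCc2ccccc2)c(OCc2ccccc2)c1)C(=O)OCc1ccccc1 | intermediate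
6 | DanBn (E)-3-[3-(benzyloxy)-4-hydroxyphenyl]prop-2-enoate (tetrabenzyl (R)-rosmarinate, caffeoyl 4-OH free) | O=C(/C=C/c1ccc(O)c(OCc2ccccc2)c1)O[C@H](Cc1ccc(OCc2ccccc2)c(OCc2ccccc2)c1)C(=O)OCc1ccccc1 | intermediate
7 | open-chain 8–5′ adduct, not isolated: [3-(benzyloxy)-4-oxocyclohexa-2,5-dien-1-ylidene]CH–CH(CO2DanBn)–Ar with Ar = 3-(benzyloxy)-2-hydroxy-5-[(E)-2-(DanBn-oxycarbonyl)vinyl]phenyl; both C8 epimers | O=C1C=CC(=CC(C(=O)O[C@H](Cc2ccc(OCc3ccccc3)c(OCc3ccccc3)c2)C(=O)OCc2ccccc2)c2cc(/C=C/C(=O)O[C@H](Cc3ccc(OCc4ccccc4)c(OCc4ccccc4)c3)C(=O)OCc3ccccc3)cc(OCc3ccccc3)c2O)C=C1OCc1ccccc1 | intermediate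
8 | DanBn trans-7-(benzyloxy)-2-[3-(benzyloxy)-4-hydroxyphenyl]-5-[(E)-3-(DanBn-oxy)-3-oxoprop-1-enyl]-2,3-dihydro-1-benzofuran-3-carboxylate; about 1:1 mixture of the (2R,3R) and (2S,3S) ring epimers, SMILES shows (2R,3R) | O=C(/C=C/c1cc(OCc4ccccc4)c2O[C@@H](c3ccc(O)c(OCc4ccccc4)c3)[C@H](C(=O)O[C@H](Cc3ccc(OCc4ccccc4)c(OCc4ccccc4)c3)C(=O)OCc3ccccc3)c2c1)O[C@H](Cc1ccc(OCc2ccccc2)c(OCc2ccccc2)c1)C(=O)OCc1ccccc1 | intermediate
9 | 2-[3-(benzyloxy)-4-oxocyclohexa-2,5-dien-1-ylidene]-2,3-dihydrobenzofuran tautomer of 10, not isolated; C3 epimers | O=C1C=CC(=C2Oc3c(OCc4ccccc4)cc(/C=C/C(=O)O[C@H](Cc4ccc(OCc5ccccc5)c(OCc5ccccc5)c4)C(=O)OCc4ccccc4)cc3C2C(=O)O[C@H](Cc2ccc(OCc3ccccc3)c(OCc3ccccc3)c2)C(=O)OCc2ccccc2)C=C1OCc1ccccc1 | intermediate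
10 | DanBn 7-(benzyloxy)-2-[3-(benzyloxy)-4-hydroxyphenyl]-5-[(E)-3-(DanBn-oxy)-3-oxoprop-1-enyl]-1-benzofuran-3-carboxylate (octabenzyl schizotenuin A) | O=C(/C=C/c1cc(OCc4ccccc4)c2oc(-c3ccc(O)c(OCc4ccccc4)c3)c(C(=O)O[C@H](Cc3ccc(OCc4ccccc4)c(OCc4ccccc4)c3)C(=O)OCc3ccccc3)c2c1)O[C@H](Cc1ccc(OCc2ccccc2)c(OCc2ccccc2)c1)C(=O)OCc1ccccc1 | intermediate
11 | schizotenuin A, (R,R) | O=C(/C=C/c1cc(O)c2oc(-c3ccc(O)c(O)c3)c(C(=O)O[C@H](Cc3ccc(O)c(O)c3)C(=O)O)c2c1)O[C@H](Cc1ccc(O)c(O)c1)C(=O)O | target

## Summary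

Total step count: 5. Longest linear sequence: 5 steps (1 → 2 → 6 → 8 → 10 → 11).

## Three steps most likely to fail

**Risk A, the oxidative homocoupling (step 3).** A realistic yield is 25–40%. The large monomer may divert to 8–O–4′ or 8–8′ dimers or to oligomers. Slight over-oxidation of 8 is harmless because it only gives 10.

- The fallback replaces radical–radical coupling by an iron-catalysed cross-dehydrogenative phenol/β-keto ester annulation, which can only engage the single free ortho position of 6.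
- It sets out from 2, 3 and 6 and comes back at 11.
- Compound 3 is C-acylated with commercial 3,4-bis(benzyloxy)benzoic acid (EDC, DMAP, CH2Cl2) to the acyl Meldrum's acid F1.
- Heating this with 2 in toluene (acylketene trapping, retention at the carbinol) gives the β-keto ester F2.
- F2 and 6 with FeCl3·6H2O (10 mol %) and (t-BuO)2 in DCE at 100 °C undergo ortho C–C coupling and cyclodehydration to the nonabenzyl benzofuran F3. This is already at the benzofuran oxidation level, so step 4 is bypassed as well.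
- The conditions of step 5 then give 11.

**Risk B, the dehydrogenation (step 4).** DDQ may attack the benzyl ethers or the danshensu benzylic CH2 groups, or over-oxidise the phenol.

- The fallback exchanges hydride abstraction for polar enolate halogenation and elimination, the logic used for oxazoline-to-oxazole oxidation.
- It sets out from 8 and comes back at 11.
- Compound 8 is capped at the 4′-OH (BnBr, K2CO3, acetone, rt) to the nonabenzyl dihydrobenzofuran F4.
- BrCCl3/DBU in CH2Cl2 at 0 °C brominates the most acidic C–H (C3, α to the ester and benzylic) to the 3-bromide F5. This loses HBr in the same flask to give the nonabenzyl benzofuran F3.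
- The conditions of step 5 then give 11. The ee of the side-chain centres must be checked after the DBU exposure.

**Risk C, the eightfold debenzylation (step 5).** The aryl ethers should cleave cleanly at −78 °C. The two benzyl esters may need warming that the polyphenol does not tolerate.

- The fallback separates the two jobs by bond type.
- It sets out from 10 and comes back at 11.
- Me3SnOH (10 equiv, DCE, 70 °C, Ar) hydrolyses by acyl–oxygen cleavage only the two unhindered, α-acyloxy-activated benzyl esters. The conjugated secondary esters are left alone, and the product is the hexabenzyl diacid F6.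
- F6 carries only aryl benzyl ethers, and BCl3/C6HMe5 kept at −78 °C converts it to 11.

## Further compounds

F1 | step 3 | 5-[3,4-bis(benzyloxy)benzoyl]-2,2-dimethyl-1,3-dioxane-4,6-dione (acyl Meldrum's acid) | CC1(C)OC(=O)C(C(=O)c2ccc(OCc3ccccc3)c(OCc3ccccc3)c2)C(=O)O1
F2 | step 3 | DanBn 3-[3,4-bis(benzyloxy)phenyl]-3-oxopropanoate (β-keto ester) | O=C(CC(=O)c1ccc(OCc2ccccc2)c(OCc2ccccc2)c1)O[C@H](Cc1ccc(OCc2ccccc2)c(OCc2ccccc2)c1)C(=O)OCc1ccccc1
F3 | step 3 | nonabenzyl schizotenuin A (10 with 4′-OBn) | O=C(/C=C/c1cc(OCc4ccccc4)c2oc(-c3ccc(OCc4ccccc4)c(OCc4ccccc4)c3)c(C(=O)O[C@H](Cc3ccc(OCc4ccccc4)c(OCc4ccccc4)c3)C(=O)OCc3ccccc3)c2c1)O[C@H](Cc1ccc(OCc2ccccc2)c(OCc2ccccc2)c1)C(=O)OCc1ccccc1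
F4 | step 4 | nonabenzyl trans-2,3-dihydroschizotenuin A (8 with 4′-OBn; both trans ring epimers, SMILES shows 2R,3R) | O=C(/C=C/c1cc(OCc4ccccc4)c2O[C@@H](c3ccc(OCc4ccccc4)c(OCc4ccccc4)c3)[C@H](C(=O)O[C@H](Cc3ccc(OCc4ccccc4)c(OCc4ccccc4)c3)C(=O)OCc3ccccc3)c2c1)O[C@H](Cc1ccc(OCc2ccccc2)c(OCc2ccccc2)c1)C(=O)OCc1ccccc1
F5 | step 4 | 3-bromo derivative of F4 (ring centres undefined, transient) | O=C(/C=C/c1cc(OCc4ccccc4)c2OC(c3ccc(OCc4ccccc4)c(OCc4ccccc4)c3)C(Br)(C(=O)O[C@H](Cc3ccc(OCc4ccccc4)c(OCc4ccccc4)c3)C(=O)OCc3ccccc3)c2c1)O[C@H](Cc1ccc(OCc2ccccc2)c(OCc2ccccc2)c1)C(=O)OCc1ccccc1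
F6 | step 5 | hexabenzyl schizotenuin A diacid (10 with both CO2Bn as CO2H) | O=C(/C=C/c1cc(OCc4ccccc4)c2oc(-c3ccc(O)c(OCc4ccccc4)c3)c(C(=O)O[C@H](Cc3ccc(OCc4ccccc4)c(OCc4ccccc4)c3)C(=O)O)c2c1)O[C@H](Cc1ccc(OCc2ccccc2)c(OCc2ccccc2)c1)C(=O)O
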